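The numbers of this flask are those of an exercise; the result is computed.

The closed, stirred vessel holds a charge of starting material at constant temperature and runs these steps:

    product ⇌ intermediate B (k1 = 5.7 × 10⁻⁶ s⁻¹)
    starting material ⇌ product (K2 = 0.59, k2 = 4.3 × 10⁻⁶ s⁻¹)
    starting material ⇌ dormant form (K3 = 0.88, k3 = 2.0 × 10⁻⁵ s⁻¹)
    intermediate A ⇌ intermediate B (K4 = 0.78, k4 = 9.2 × 10⁻⁷ s⁻¹)
    starting material ⇌ intermediate A (K5 = 0.38, k5 = 4.1 × 10⁻⁵ s⁻¹)

starting material 0.10 M; time 15 d

- why nothing more happens at 15 d, or that something still does (all of the starting material has reacted / it is still moving / forward and back rates have come level)
- amount of product at 15 d, in percent of the starting material charged
- amount of intermediate A at 15 d, in percent of the starting material charged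
- amount of product if the flask were left three thousand times as long, in percent of the starting material charged

- the reaction counts as stopped when no species that holds the starting material changes by six tenths of a point or more over the second half of the time
- run time (flask): 15 d

The ledger follows each mole of starting material charged, which must stand in one of the listed forms. If the flask reaches equilibrium, each entry can be written in parts per part of starting material:

[starting material]: 1
[product]: 0.59
[dormant form]: 0.88
[intermediate A]: 0.38
[intermediate B]: 0.38 × 0.78 = 0.296
ledger total: 3.15

The entry for intermediate B comes out alike by way of intermediate A or of product, since the constant of the step from product to intermediate B is written to close that loop. The ledger total, the parts held in the listed forms per part of starting material at equilibrium, turns an entry into a share of the charge: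

product: 0.59 / 3.15 = 18.7%
intermediate A: 0.38 / 3.15 = 12.1%

These shares need the books to close within the run. The step between the intermediates is slower than the relaxations of starting material with its neighbours, with a relaxation half-life of 3.82 d by itself. The run of 15 d is longer than that by a factor of 3.93. This reckoning therefore commits to forward and back rates having come level under thermodynamic control, with the same product share after the long wait.

The forecast says that forward and back rates have come level, with product 18.75%, intermediate A 12.08% and 18.75% of product after the long wait, concluding “so the system has reached equilibrium”.

In the flask forward and back rates have come level, with product at 18.7%, intermediate A at 12.1% and 18.8% of product after the long wait. This flask already holds 18.5% of its charge as product at 7.50 d. Applied to intermediate B, the ledger total gives 9.41%, and this flask holds 9.42% at 15.0 d. The ledger total contains no concentration, so for the neighbour flask charged with 0.040 M it gives 0.00749 M of product, and that flask holds 18.7% of its charge as product at 15.0 d.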